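**Retrosynthetic overview**

1. Target 31 ⇐ (Si–O cleavage) TBS-lactone 30 ⇐ [O–C6, key step] macrocyclic methyl 1-(hydroxymethyl)-2-alkenylcyclopropane-1-carboxylate 27: the α-methylene-γ-butyrolactone is unveiled last by a strain-releasing cyclopropylcarbinyl→homoallyl opening with lactonisation.
2. Enabling feature: the lactone oxygen sits on C6, which is allylic to the ring alkene C4=C5, and C6, C7 and C11 of the lactone form a three-carbon unit with the exocyclic C13 on C11. C6–C7–C11 can therefore be stored as a cyclopropane with C13 as CH2–X; breaking C6–C11 creates C11=C13 and an allylic electrophile at C6 within reach of the C12 carboxyl oxygen.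
3. 27 ⇐ acid 25 ⇐ [C4–C5] intramolecular vinylogous aldol/lactonisation/E1cB of furanone–cyclopropanecarbaldehyde 22 (closes the ten-membered carbocycle, sets Z-C4=C5, differentiates the two esters on C11).
4. 22 ⇐ [C6–C11, C7–C11] organocatalytic cyclopropanation of enal 20 ⇐ cross-metathesis and esterification ⇐ furanone 14 ⇐ [C1–C2, O–C3] butynylation/cyclisation ⇐ [C8–C9] γ-alkoxyallylboration of aldehyde 4 ⇐ lactic-acid dioxolanone 1 (C10).
5. Ring order: 3(2H)-furanone → cyclopropane (temporary) → ten-membered carbocycle → γ-lactone (cyclopropane opened).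

Key step: step 13

Remark (numbering used in the text, germacrane): C1 furanone C=O, C2 furanone CH=, C3 furanone O–C=, C4 (bears C15H3), C5 =CH, C6 lactone O–CH, C7, C8 (ester), C9 (OH), C10 (quaternary, bears C14H3), C11 (=CH2 carbon), C12 lactone C=O, C13 exocyclic CH2.

Assumption: 1, 5, 17 and (+)-B-methoxydiisopinocampheylborane are taken as purchasable (1 is otherwise one step from (S)-lactic acid and pivalaldehyde, 5 one step from allyl alcohol).

Remark: the configuration at C11 in 24–28 follows from the lactone trap of step 11 and is immaterial, because C11 becomes sp2 in step 13.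

**Route**

Step 1
Reactants: 1 (2S,5S)-2-tert-butyl-5-methyl-1,3-dioxolan-4-one; 2 formaldehyde
Product: 3 (2S,5R)-2-tert-butyl-5-(hydroxymethyl)-5-methyl-1,3-dioxolan-4-one
Conditions: LDA, THF, −78 °C; CH2O (gas, from cracked paraformaldehyde), −78 → −40 °C; aq. NH4Cl
Reagents that add atoms: formaldehyde (2), C=O
Why: Aldol-type hydroxymethylation of the lithium enolate of the lactic-acid acetal (self-regeneration of stereocentres): the electrophile enters anti to the tert-butyl group, so the lactate configuration is reproduced and the quaternary carbinol carbon C10 is set.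

Step 2
Reactants: 3 (2S,5R)-2-tert-butyl-5-(hydroxymethyl)-5-methyl-1,3-dioxolan-4-one
Product: 4 (2S,5R)-2-tert-butyl-5-formyl-5-methyl-1,3-dioxolan-4-one
Conditions: Dess–Martin periodinane, CH2Cl2, 0 °C → rt
Reagents that add atoms: none
Why: Dess–Martin oxidation of a primary alcohol to a non-enolisable aldehyde, so C10 cannot epimerise.

Step 3
Reactants: 4 (2S,5R)-2-tert-butyl-5-formyl-5-methyl-1,3-dioxolan-4-one; 5 allyl methoxymethyl ether
Product: 7 (2S,5R)-2-tert-butyl-5-[(1R,2S)-1-hydroxy-2-(methoxymethoxy)but-3-en-1-yl]-5-methyl-1,3-dioxolan-4-one, via allylborane 6 (not isolated)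
Conditions: 5, s-BuLi, THF, −78 °C; (+)-Ipc2BOMe; BF3·OEt2; then 4, −78 °C; ethanolamine work-up
Reagents that add atoms: allyl methoxymethyl ether (5), C=CCOCOC
Why: Asymmetric γ-alkoxyallylboration through a chair Zimmerman–Traxler transition state: the Z-configured γ-alkoxyallylborane gives the syn C8/C9 relationship, and the isopinocampheyl groups derived from (−)-α-pinene direct attack to the Re face of the aldehyde, which sets C9 (R) and C8 (S) under reagent control.

Step 4
Reactants: 7 (2S,5R)-2-tert-butyl-5-[(1R,2S)-1-hydroxy-2-(methoxymethoxy)but-3-en-1-yl]-5-methyl-1,3-dioxolan-4-one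
Product: 8 (2S,5R)-2-tert-butyl-5-[(1R,2S)-1-(tert-butyldimethylsilyloxy)-2-(methoxymethoxy)but-3-en-1-yl]-5-methyl-1,3-dioxolan-4-one
Conditions: TBSOTf, 2,6-lutidine, CH2Cl2, −40 → 0 °C
Reagents that add atoms: tert-butyldimethylsilyl trifluoromethanesulfonate, CC(C)(C)[Si](C)(C)OS(=O)(=O)C(F)(F)F
Why: Silylation of the hindered secondary C9 alcohol with the silyl triflate; the silyl ether blocks retro-aldol cleavage of the C9–C10 bond in all later basic steps.

Step 5
Reactants: 8 TBS ether of 7; 9 but-1-yne
Product: 12 (3S,4R,5R)-4-(tert-butyldimethylsilyloxy)-5-hydroxy-3-(methoxymethoxy)-5-methyldec-1-en-7-yn-6-one, via lithium butynide 10 (not isolated), via lithium hemiketal 11 (not isolated)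
Conditions: 9, n-BuLi, THF, −78 °C; then 8, −78 °C; AcOH quench, then aq. NaHCO3
Reagents that add atoms: but-1-yne (9), CCC#C
Why: Acetylide addition to the lactone-type carbonyl of the dioxolanone; the cyclic lithium hemiketal should persist at −78 °C (no second addition) and collapses on protic work-up with loss of pivalaldehyde, which removes the auxiliary acetal and gives the α'-hydroxy ynone with C10 untouched.

Step 6
Reactants: 12 (3S,4R,5R)-4-(tert-butyldimethylsilyloxy)-5-hydroxy-3-(methoxymethoxy)-5-methyldec-1-en-7-yn-6-one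
Product: 14 (2R)-2-[(1R,2S)-1-(tert-butyldimethylsilyloxy)-2-(methoxymethoxy)but-3-en-1-yl]-5-ethyl-2-methylfuran-3(2H)-one, via enaminone 13 (not isolated)
Conditions: Et2NH, EtOH, rt
Reagents that add atoms: none
Why: Amine-mediated cycloisomerisation of an α'-hydroxy ynone to a 3(2H)-furanone: aza-Michael addition of Et2NH gives the enaminone, and the tertiary C10 hydroxyl closes the five-membered ring at C3 by addition–elimination with loss of the amine, without touching a stereocentre.

Step 7
Reactants: 14 (2R)-2-[(1R,2S)-1-(tert-butyldimethylsilyloxy)-2-(methoxymethoxy)but-3-en-1-yl]-5-ethyl-2-methylfuran-3(2H)-one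
Product: 16 (2R)-2-[(1R,2S)-1-(tert-butyldimethylsilyloxy)-2-hydroxybut-3-en-1-yl]-5-ethyl-2-methylfuran-3(2H)-one, via bromomethyl ether 15 (not isolated)
Conditions: Me2BBr, CH2Cl2, −78 °C; then THF/sat. aq. NaHCO3
Reagents that add atoms: none
Why: Lewis-acid cleavage of the methoxymethyl acetal by the bromoborane at −78 °C (to the bromomethyl ether, hydrolysed on work-up) is selective for the acetal over the secondary TBS ether and leaves the C8 configuration unchanged.

Step 8
Reactants: 16 (2R)-2-[(1R,2S)-1-(tert-butyldimethylsilyloxy)-2-hydroxybut-3-en-1-yl]-5-ethyl-2-methylfuran-3(2H)-one; 17 (R)-2-methylbutanoic acid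
Product: 18 (1R,2S)-1-(tert-butyldimethylsilyloxy)-1-[(2R)-5-ethyl-2-methyl-3-oxo-2,3-dihydrofuran-2-yl]but-3-en-2-yl (2R)-2-methylbutanoate
Conditions: DCC, DMAP (cat.), CH2Cl2, 0 °C → rt
Reagents that add atoms: (R)-2-methylbutanoic acid (17), CC[C@@H](C)C(=O)O
Why: Steglich esterification of the C8 alcohol with retention at C8; the mild, alkoxide-free conditions are chosen to avoid epimerisation of the acid and 1,2-silyl migration from O9.

Step 9
Reactants: 18 allylic ester; 19 (E)-but-2-enal
Product: 20 (1R,2S,3E)-1-(tert-butyldimethylsilyloxy)-1-[(2R)-5-ethyl-2-methyl-3-oxo-2,3-dihydrofuran-2-yl]-5-oxopent-3-en-2-yl (2R)-2-methylbutanoate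
Conditions: Hoveyda–Grubbs II (5 mol %), crotonaldehyde (5 equiv), CH2Cl2, 40 °C
Reagents that add atoms: (E)-but-2-enal (19), C/C=C/C=O
Why: Olefin cross-metathesis of the terminal alkene with excess crotonaldehyde gives the E-enal (thermodynamic geometry) with loss of propene, while the trisubstituted furanone alkene is inert.

Step 10
Reactants: 20 γ-acyloxy enal; 21 dimethyl bromomalonate
Product: 22 dimethyl (2R,3R)-2-formyl-3-[(1S,2R)-2-(tert-butyldimethylsilyloxy)-2-[(2R)-5-ethyl-2-methyl-3-oxo-2,3-dihydrofuran-2-yl]-1-[(2R)-2-methylbutanoyloxy]ethyl]cyclopropane-1,1-dicarboxylate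
Conditions: (S)-α,α-diphenylprolinol trimethylsilyl ether (20 mol %), 2,6-lutidine, CH2Cl2, 0 °C → rt
Reagents that add atoms: dimethyl bromomalonate (21), COC(=O)C(Br)C(=O)OC
Why: Organocatalytic Michael-initiated ring closure: the bromomalonate anion adds to C7 of the E-iminium ion on the face remote from the diphenyl(silyloxy)methyl group (sets C7), and the resulting enamine displaces bromide in a 3-exo-tet closure that places the formyl group trans to C8 (sets C6); catalyst control is expected to override the adjacent C8 centre.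

Step 11
Reactants: 22 cyclopropanecarbaldehyde diester
Product: 25 macrocyclic acid (ten-membered carbocycle, Z-C4=C5, C11 bearing CO2H trans to C8 and CO2Me cis to C8), via aldol adduct 23 (not isolated), via bicyclic lactone 24 (not isolated)
Conditions: LiHMDS (1.1 equiv), THF (2 mM), −78 → 0 °C; then 0.5 M HCl
Reagents that add atoms: none
Why: Intramolecular vinylogous aldol reaction of the furanone dienolate (γ-carbon C4) with the non-enolisable cyclopropanecarbaldehyde (C5) closes the ten-membered carbocycle, the aldolate is trapped as the γ-lactone by the ester syn to it on C11 (which fixes C11), and methoxide-induced E1cB opening expels the carboxylate to give the C4=C5 alkene, whose Z geometry is imposed by the nine-membered oxacycle that contains it.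

Step 12
Reactants: 25 macrocyclic acid
Product: 27 macrocyclic methyl 1-(hydroxymethyl)cyclopropane-1-carboxylate (C13H2OH on C11), via mixed anhydride 26 (not isolated)
Conditions: i-BuOCOCl, N-methylmorpholine, THF, −15 °C; then NaBH4, H2O, −15 → 0 °C
Reagents that add atoms: none
Why: Mixed-carbonic-anhydride activation followed by borohydride reduction should be chemoselective for the activated acyl group over the methyl ester, the C8 ester and the vinylogous-ester ketone, and gives the primary cyclopropylcarbinyl alcohol without touching a stereocentre.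

Step 13
Reactants: 27 macrocyclic methyl 1-(hydroxymethyl)cyclopropane-1-carboxylate
Product: 30 9-O-TBS ether of the target (α-methylene-γ-butyrolactone closed), via mesylate 28 (not isolated), via allylic bromide 29 (not isolated)
Conditions: MsCl, Et3N, CH2Cl2, −30 °C; then MgBr2·OEt2 (3 equiv), CH2Cl2/Et2O, 0 → 40 °C
Reagents that add atoms: none
Why: Mesylation turns C13 into a cyclopropylcarbinyl leaving group, and MgBr2 then triggers the cyclopropylcarbinyl→homoallyl rearrangement: bromide attacks the allylic ring carbon C6 anti to the breaking C6–C11 bond while C11=C13 forms, releasing the cyclopropane strain (about 27 kcal/mol) and giving allylic bromide 29. The carbonyl oxygen of the neighbouring methyl ester then displaces the allylic bromide in a 5-exo-tet closure that forms the O–C6 bond, and bromide demethylates the resulting methoxy-oxocarbenium ion to the α-methylene-γ-butyrolactone. The closest known reaction type is the conversion of 1-(hydroxymethyl)cyclopropane-1-carboxylates into α-methylene-γ-butyrolactones through homoallylic halides. C6 is the only new stereocentre: two successive inversions amount to retention, so the trans-cyclopropane of step 10 is translated into the trans-fused (6R) lactone, and if the bromide epimerises by halide exchange the closure should still funnel to the trans-lactone, because the transition state for the cis-fused isomer eclipses C5 and C8 inside the ten-membered ring. The step needs cleavage of C11–C6 rather than C11–C7, which the alkenyl group on C6 secures by allylic activation, and retention of the Z-C4=C5 geometry, which the furanone bridge locks.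

Step 14
Reactants: 30 9-O-TBS ether of the target
Product: 31 CNP0146060.1
Conditions: HF·pyridine, pyridine/THF, 0 °C → rt
Reagents that add atoms: none
Why: Fluoride-mediated Si–O cleavage under non-basic conditions frees the C9 hydroxyl while avoiding retro-aldol cleavage of C9–C10, acyl migration from O8 to O9 and conjugate addition to the methylene lactone.

**Compound list**

1 | (2S,5S)-2-tert-butyl-5-methyl-1,3-dioxolan-4-one | C[C@@H]1O[C@H](C(C)(C)C)OC1=O | starting material
2 | formaldehyde | C=O | starting material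
3 | (2S,5R)-2-tert-butyl-5-(hydroxymethyl)-5-methyl-1,3-dioxolan-4-one | C[C@]1(CO)O[C@H](C(C)(C)C)OC1=O | intermediate
4 | (2S,5R)-2-tert-butyl-5-formyl-5-methyl-1,3-dioxolan-4-one | C[C@]1(C=O)O[C@H](C(C)(C)C)OC1=O | intermediate
5 | allyl methoxymethyl ether | C=CCOCOC | starting material
6 | [(Z)-3-(methoxymethoxy)prop-2-en-1-yl]diisopinocampheylborane (isopinocampheyl groups from (−)-α-pinene) | COCO/C=C\CB([C@H]1C[C@H]2C[C@@H]([C@@H]1C)C2(C)C)[C@H]1C[C@H]2C[C@@H]([C@@H]1C)C2(C)C | intermediate
7 | (2S,5R)-2-tert-butyl-5-[(1R,2S)-1-hydroxy-2-(methoxymethoxy)but-3-en-1-yl]-5-methyl-1,3-dioxolan-4-one | C[C@]1([C@H](O)[C@@H](OCOC)C=C)O[C@H](C(C)(C)C)OC1=O | intermediate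
8 | (2S,5R)-2-tert-butyl-5-[(1R,2S)-1-(tert-butyldimethylsilyloxy)-2-(methoxymethoxy)but-3-en-1-yl]-5-methyl-1,3-dioxolan-4-one | C[C@]1([C@H](O[Si](C)(C)C(C)(C)C)[C@@H](OCOC)C=C)O[C@H](C(C)(C)C)OC1=O | intermediate
9 | but-1-yne | CCC#C | starting material
10 | lithium but-1-yn-1-ide | [Li]C#CCC | intermediate
11 | lithium hemiketal alkoxide from addition of 10 to the lactone carbonyl of 8 (new hemiketal centre undefined) | CCC#CC1(O[Li])O[C@@H](C(C)(C)C)O[C@]1(C)[C@H](O[Si](C)(C)C(C)(C)C)[C@@H](OCOC)C=C | intermediate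
12 | (3S,4R,5R)-4-(tert-butyldimethylsilyloxy)-5-hydroxy-3-(methoxymethoxy)-5-methyldec-1-en-7-yn-6-one | CCC#CC(=O)[C@](C)(O)[C@H](O[Si](C)(C)C(C)(C)C)[C@@H](OCOC)C=C | intermediate
13 | β-(diethylamino) enone from aza-Michael addition of Et2NH to 12 (alkene geometry undefined) | CCC(=CC(=O)[C@](C)(O)[C@H](O[Si](C)(C)C(C)(C)C)[C@@H](OCOC)C=C)N(CC)CC | intermediate
14 | (2R)-2-[(1R,2S)-1-(tert-butyldimethylsilyloxy)-2-(methoxymethoxy)but-3-en-1-yl]-5-ethyl-2-methylfuran-3(2H)-one | CCC1=CC(=O)[C@](C)(O1)[C@H](O[Si](C)(C)C(C)(C)C)[C@@H](OCOC)C=C | intermediate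
15 | bromomethyl ether of 16 (OCH2Br on C8) | CCC1=CC(=O)[C@](C)(O1)[C@H](O[Si](C)(C)C(C)(C)C)[C@@H](OCBr)C=C | intermediate
16 | (2R)-2-[(1R,2S)-1-(tert-butyldimethylsilyloxy)-2-hydroxybut-3-en-1-yl]-5-ethyl-2-methylfuran-3(2H)-one | CCC1=CC(=O)[C@](C)(O1)[C@H](O[Si](C)(C)C(C)(C)C)[C@@H](O)C=C | intermediate
17 | (R)-2-methylbutanoic acid | CC[C@@H](C)C(=O)O | starting material
18 | (1R,2S)-1-(tert-butyldimethylsilyloxy)-1-[(2R)-5-ethyl-2-methyl-3-oxo-2,3-dihydrofuran-2-yl]but-3-en-2-yl (2R)-2-methylbutanoate | CCC1=CC(=O)[C@](C)(O1)[C@H](O[Si](C)(C)C(C)(C)C)[C@@H](OC(=O)[C@H](C)CC)C=C | intermediate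
19 | (E)-but-2-enal (crotonaldehyde) | C/C=C/C=O | starting material
20 | (1R,2S,3E)-1-(tert-butyldimethylsilyloxy)-1-[(2R)-5-ethyl-2-methyl-3-oxo-2,3-dihydrofuran-2-yl]-5-oxopent-3-en-2-yl (2R)-2-methylbutanoate | CCC1=CC(=O)[C@](C)(O1)[C@H](O[Si](C)(C)C(C)(C)C)[C@@H](OC(=O)[C@H](C)CC)/C=C/C=O | intermediate
21 | dimethyl bromomalonate | COC(=O)C(Br)C(=O)OC | starting material
22 | dimethyl (2R,3R)-2-formyl-3-[(1S,2R)-2-(tert-butyldimethylsilyloxy)-2-[(2R)-5-ethyl-2-methyl-3-oxo-2,3-dihydrofuran-2-yl]-1-[(2R)-2-methylbutanoyloxy]ethyl]cyclopropane-1,1-dicarboxylate | CCC1=CC(=O)[C@](C)(O1)[C@H](O[Si](C)(C)C(C)(C)C)[C@@H](OC(=O)[C@H](C)CC)[C@@H]1[C@@H](C=O)C1(C(=O)OC)C(=O)OC | intermediate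
23 | macrocyclic aldol adduct: ten-membered carbocycle closed by the C4–C5 bond, C5–OH, trans-fused cyclopropane diester (C4 and C5 as diastereomer mixture) | COC(=O)C1(C(=O)OC)[C@@H]2C(O)C(C)C3=CC(=O)[C@](C)(O3)[C@H](O[Si](C)(C)C(C)(C)C)[C@@H](OC(=O)[C@H](C)CC)[C@@H]12 | intermediate
24 | bicyclic lactone of 23: C5–O acylated by the C11 ester syn to it (C4 and C5 as diastereomer mixture) | COC(=O)[C@]14C(=O)OC2C(C)C3=CC(=O)[C@](C)(O3)[C@H](O[Si](C)(C)C(C)(C)C)[C@@H](OC(=O)[C@H](C)CC)[C@@H]1[C@@H]24 | intermediate
25 | macrocyclic acid: Z-C4=C5, cyclopropane C6–C7–C11 with CO2H (trans to C8) and CO2Me (cis to C8) on C11, C8 (R)-2-methylbutanoate, C9 OTBS | COC(=O)[C@@]1(C(=O)O)[C@@H]2/C=C(/C)C3=CC(=O)[C@](C)(O3)[C@H](O[Si](C)(C)C(C)(C)C)[C@@H](OC(=O)[C@H](C)CC)[C@@H]12 | intermediate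
26 | isobutyl carbonic mixed anhydride of 25 | COC(=O)[C@@]1(C(=O)OC(=O)OCC(C)C)[C@@H]2/C=C(/C)C3=CC(=O)[C@](C)(O3)[C@H](O[Si](C)(C)C(C)(C)C)[C@@H](OC(=O)[C@H](C)CC)[C@@H]12 | intermediate
27 | macrocyclic methyl 1-(hydroxymethyl)cyclopropane-1-carboxylate (CO2H of 25 reduced to C13H2OH) | COC(=O)[C@@]1(CO)[C@@H]2/C=C(/C)C3=CC(=O)[C@](C)(O3)[C@H](O[Si](C)(C)C(C)(C)C)[C@@H](OC(=O)[C@H](C)CC)[C@@H]12 | intermediate
28 | methanesulfonate of 27 | COC(=O)[C@@]1(COS(C)(=O)=O)[C@@H]2/C=C(/C)C3=CC(=O)[C@](C)(O3)[C@H](O[Si](C)(C)C(C)(C)C)[C@@H](OC(=O)[C@H](C)CC)[C@@H]12 | intermediate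
29 | ring-opened allylic bromide: methyl 2-substituted acrylate on C7, bromide on C6 (inverted relative to the cyclopropane) | C=C(C(=O)OC)[C@H]1[C@@H](Br)/C=C(/C)C2=CC(=O)[C@](C)(O2)[C@H](O[Si](C)(C)C(C)(C)C)[C@H]1OC(=O)[C@H](C)CC | intermediate
30 | 9-O-tert-butyldimethylsilyl ether of the target | C=C1C(=O)O[C@@H]2/C=C(/C)C3=CC(=O)[C@](C)(O3)[C@H](O[Si](C)(C)C(C)(C)C)[C@@H](OC(=O)[C@H](C)CC)[C@@H]12 | intermediate
31 | CNP0146060.1: (6R,7S,8S,9R,10R)-9-hydroxy-8-[(2R)-2-methylbutanoyloxy]-1-oxo-3,10-epoxygermacra-2,4(Z),11(13)-trien-12,6-olide | C=C1C(=O)O[C@@H]2/C=C(/C)C3=CC(=O)[C@](C)(O3)[C@H](O)[C@@H](OC(=O)[C@H](C)CC)[C@@H]12 | target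

Total step count: 14. Longest linear sequence: 14 steps (1 → 31).

**Steps most likely to fail, with fallbacks**

Step 11 (macrocyclisation cascade). The ring closure may lose to intermolecular aldol oligomerisation, to retro-aldol reversal before the lactone trap engages, or to addition of the amide base to the aldehyde; the released methoxide may also attack the C8 ester. The fallback sets out from 22 and replaces the reversible lithium-dienolate closure by an irreversible Lewis-acid-driven one. Soft enolisation (TMSOTf, Et3N, CH2Cl2, −78 °C) would give the trimethylsilyl dienol ether F1. Slow addition of F1 to BF3·OEt2 (CH2Cl2, −78 °C, 1 mM) would close the ring by an intramolecular vinylogous Mukaiyama aldol reaction. Aqueous work-up would give the aldol adduct, which is compound 23 of the route; 23 would then be isolated and treated with DBU (THF, 0 °C → rt) to run the lactonisation/E1cB sequence to 25.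

Step 13 (key step). Configurational control at C6 may be lost through bromide exchange or a free allyl cation, giving cis-fused lactone; HBr may be eliminated toward a triene; or the demethylative closure may stall at the bromide stage. The fallback sets out from acid 25 and forms the same O–C6 bond through a π-allyl palladium intermediate instead of a cyclopropylcarbinyl cation. Pd(PPh3)4 (THF, rt) would ionise the vinylcyclopropane, which carries two acceptors on C11, with inversion, and the carboxylate would attack C6 anti to palladium (net retention) to give the α-(methoxycarbonyl) lactone F2. Selective methyl ester cleavage (Me3SnOH, 1,2-dichloroethane, 70 °C) would give the α-carboxy lactone F3. Decarboxylative Mannich methylenation (aq. HCHO, Et2NH; then NaOAc, AcOH, 80 °C) would return to 30.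

Step 10 (cyclopropanation). The γ-acyloxy enal may lose the ester by dienamine-mediated elimination under the basic conditions, and substrate bias from C8 may erode the catalyst-controlled face selectivity at C7. The fallback sets out from enal 20 and separates the stereodefining C–C bond formation from the ring closure. Base-free iminium-catalysed Michael addition of dimethyl malonate (same (S)-catalyst, EtOH, 0 °C) would give the malonate aldehyde F4. Oxidative ring closure (I2, K2CO3, CH2Cl2: α-iodination of the malonate carbon and intramolecular C-alkylation by the aldehyde enolate, trans by thermodynamic preference) would return to 22.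

Further compounds
F1 | step 11 | trimethylsilyl dienol ether of 22 (5-ethylidene-3-(trimethylsilyloxy)-2,5-dihydrofuran form, ethylidene geometry undefined) | CC=C1C=C(O[Si](C)(C)C)[C@](C)(O1)[C@H](O[Si](C)(C)C(C)(C)C)[C@@H](OC(=O)[C@H](C)CC)[C@@H]1[C@@H](C=O)C1(C(=O)OC)C(=O)OC
F2 | step 13 | 9-O-TBS trans-lactone bearing CO2Me and H on C11 in place of the methylene group (C11 undefined) | COC(=O)C1C(=O)O[C@@H]2/C=C(/C)C3=CC(=O)[C@](C)(O3)[C@H](O[Si](C)(C)C(C)(C)C)[C@@H](OC(=O)[C@H](C)CC)[C@@H]12
F3 | step 13 | 9-O-TBS trans-lactone bearing CO2H and H on C11 (C11 undefined) | OC(=O)C1C(=O)O[C@@H]2/C=C(/C)C3=CC(=O)[C@](C)(O3)[C@H](O[Si](C)(C)C(C)(C)C)[C@@H](OC(=O)[C@H](C)CC)[C@@H]12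
F4 | step 10 | Michael adduct of dimethyl malonate with enal 20 (malonate on C7, free aldehyde) | CCC1=CC(=O)[C@](C)(O1)[C@H](O[Si](C)(C)C(C)(C)C)[C@@H](OC(=O)[C@H](C)CC)[C@H](CC=O)C(C(=O)OC)C(=O)OC
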